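Atom numbers are those of the target throughout: O1, C2, C3, C3a, C4, C5, C6, C7, C7a. Ring A is the six-membered carbocycle C3a–C4–C5–C6–C7–C7a; ring B is the dihydrofuran O1–C2–C3–C3a–C7a.

## The problem

The target is a 3a-allyl-2-aryl-3-methyl-3,3a-dihydrobenzofuran-6(2H)-one. Ring A is a cross-conjugated cyclohexa-2,5-dienone with a methoxy group on C5, fused along C3a–C7a to ring B, so that O1–C7a=C7–C6=O is a vinylogous ester. The hardest atom is C3a: it is quaternary, sits at the ring fusion between two sp2 carbons, carries the allyl group, and cannot be epimerised once made. It is one of three contiguous stereocentres (2S,3S,3aS), with aryl and methyl trans on ring B and the allyl group trans to the methyl and cis to the aryl group. C2 and C3 are an easy pair in an open chain (a benzylic carbinol next to an enolisable benzylic methine); C3 stands directly on C3a and is the natural controller of that centre. The feature that makes the key step possible is that ring A is the keto form of a para-alkylated phenol: C6=O is the phenol oxygen, C3a is its para carbon, and C4=C5 and C7=C7a (with O1 on C7a) are the remaining arene bonds. The C3a–allyl bond can therefore be made by dearomatising a flat (2S,3S)-dihydrobenzofuran-6-ol with the C3 methyl group beside the reacting carbon. The dienone must be formed late, cold and under kinetic control: [3,3] shifts of the allyl group to C7 or to the C6 oxygen, or an acid-induced dienone–phenol shift, return it to an arene. The benzylic C2–O1 ether (acid, hydrogenolysis), the allyl group (hydrogenation, divalent palladium) and the vinylogous ester (nucleophiles) also limit the reagents that can be used after it.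

## Retrosynthesis

**12 ⇒ 9 (C5–O bond).** The C5 methoxy group is removed first, through the hydroxy methoxy ketone 11 and the epoxide 10. A donor on C5 of the arene would turn C5 into an oxocarbenium carbon in the oxidised phenol and draw the nucleophile there, so it is left out until the quaternary carbon exists. Precursor 9 differs from 12 only by that group. The forward steps must tell the C4=C5 enone from the C7=C7a vinylogous ester and the allyl group; nucleophilic epoxidation does.

**9 ⇒ 7 (C3a–allyl bond, key step).** Cutting the allyl group from C3a turns ring A into a phenol. Against the neighbouring cuts (C3a–C3 together with O1–C2), this one leaves C2 and C3 in a configurationally robust aromatic dihydrobenzofuran, where the C3 methyl group lies in a ring next to the carbon that reacts. Precursor 7 has a flat ring A, two stereocentres and no quaternary carbon. The forward reaction, oxidative para-allylation through the aryloxy-λ3-iodane 8, must attack C3a and not C5 or C7, on the face opposite the C3 methyl group, without equilibration.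

**7 ⇒ 6 ⇒ 5 (O1–C7a bond).** Ring B is opened at the aryl–oxygen bond, not at the benzylic O1–C2 bond. Both stereocentres can then be made in the acyclic alcohol 5 and carried into the ring without a bond to either being broken. Precursor 5 is an aryl chloride with a secondary alcohol. A benzyl ether masks the later phenol oxygen on C6 and is removed from 6 by hydrogenolysis.

**5 ⇒ 4 (C2–H bond).** The carbinol comes from ketone 4, whose α-carbon (C3) is a labile benzylic methine. One catalytic reduction with dynamic kinetic resolution sets C2 and C3 together; precursor 4 is racemic and needs no stereocontrol.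

**4 ⇒ 2 + 3 (C3–C3a bond); 2 ⇒ 1.** The aryl–Cα bond is cut to give two halves of similar size: aryl bromide 2 and propiophenone 3, joined by palladium-catalysed enolate arylation. The bromine of 2 must react and the chlorine must stay for the later ring closure. 2 is the benzyl ether of phenol 1.

## Roads not taken

**Alternative 1:** Cut C3–C3a and O1–C2 together (the obvious route). The forward key step is the acid-induced cationic [3+2] cycloaddition of quinone monoketal A1 with the (E)-propenylarene A2, which builds ring B and the quaternary carbon in one step from two flat pieces. Both partners are achiral and the reactive cation offers no handle for absolute control. The benzylic cation formed after the first C–C bond can close on C7 instead of on oxygen (the [5+2] mode). The C3/C3a relation is fixed by the approach of an acyclic alkene, with nothing that obliges methyl and allyl to end trans. The chosen plan sets the absolute configuration by catalysis and puts C3 in a ring next to C3a before that centre is made.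

**Alternative 2:** Keep the C3a–allyl cut but carry the C5 methoxy group on the arene. This means allylating phenol A3 directly, or heating its allyl ether A4 (Claisen to C5, then Cope to C3a). It would save two steps. In the oxidised phenol the methoxy group localises the charge on C5, so the allylsilane is expected to add there; a later [3,3] shift from C5 to C3a would only copy a C5 configuration that nothing controls. The thermal route runs uphill from an aryl allyl ether to a dienone, and the free ortho carbon C7 drains the system irreversibly through ortho-Claisen shift and enolisation.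

**Alternative 3:** Make the quaternary carbon by Birch reductive allylation of benzoic acid A5 to the dihydro acid A6, then allylic oxidation to dienone A7. This delivers ring A with all three oxygens and the allyl-bearing quaternary carbon in two steps. The carboxyl carbon (the future C3) must then be turned into CH(CH3)–CH(Ar)–O: two stereocentres beside a quaternary carbon in an open chain with no ring to relay from, in the presence of two acid-labile enol ethers. The absolute configuration at C3a would need a stoichiometric auxiliary. The chosen plan has fewer steps after the dearomatisation and a ring-based relay.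

Key step: step 6

Assumption: 4-bromo-3-chlorophenol (1) and 1-(3,4,5-trimethoxyphenyl)propan-1-one (3) are taken as catalogue compounds.

## Steps

Step 1
Reactants: 1 4-bromo-3-chlorophenol
Product: 2 4-(benzyloxy)-1-bromo-2-chlorobenzene
Conditions: BnBr, K2CO3, DMF, rt
Reagents that add atoms: benzyl bromide, BrCc1ccccc1
Why: Williamson ether synthesis; the benzyl ether masks the oxygen that becomes the C6 phenol through the basic palladium steps.

Step 2
Reactants: 2 4-(benzyloxy)-1-bromo-2-chlorobenzene; 3 1-(3,4,5-trimethoxyphenyl)propan-1-one
Product: 4 (±)-2-[4-(benzyloxy)-2-chlorophenyl]-1-(3,4,5-trimethoxyphenyl)propan-1-one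
Conditions: Pd2(dba)3 (1 mol %), Xantphos (2.5 mol %), NaOtBu, toluene, 80 °C
Reagents that add atoms: none
Why: Palladium-catalysed ketone α-arylation forms the C3–C3a bond; zerovalent palladium with this bisphosphine inserts into C–Br and leaves the C–Cl bond for step 4, and the tertiary α-carbon of 4 is not arylated again. The new centre is racemic and labile and is settled in step 3.

Step 3
Reactants: 4 (±)-2-[4-(benzyloxy)-2-chlorophenyl]-1-(3,4,5-trimethoxyphenyl)propan-1-one
Product: 5 (1S,2S)-2-[4-(benzyloxy)-2-chlorophenyl]-1-(3,4,5-trimethoxyphenyl)propan-1-ol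
Conditions: RuCl[(S,S)-TsDPEN](p-cymene) (2 mol %), HCO2H/Et3N (1:1), DMF, 40 °C
Reagents that add atoms: none
Why: Noyori asymmetric transfer hydrogenation with dynamic kinetic resolution: the α-aryl ketone epimerises through its enol in the amine-rich medium while the (S,S)-catalyst gives the (1S)-carbinol, as with aryl alkyl ketones. It should reduce fastest the ketone enantiomer for which that hydride delivery is also anti to the α-aryl group (Felkin–Anh sense), giving the like (1S,2S) isomer, as in dynamic reductions of 1,2-diarylpropan-1-ones. C2 and C3 of the target are both set here.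

Step 4
Reactants: 5 (1S,2S)-2-[4-(benzyloxy)-2-chlorophenyl]-1-(3,4,5-trimethoxyphenyl)propan-1-ol
Product: 6 (2S,3S)-6-(benzyloxy)-3-methyl-2-(3,4,5-trimethoxyphenyl)-2,3-dihydrobenzofuran
Conditions: Pd(OAc)2 (3 mol %), t-BuXPhos (4 mol %), Cs2CO3, toluene, 80 °C
Reagents that add atoms: none
Why: Buchwald–Hartwig-type intramolecular C–O coupling of the aryl chloride with the secondary alkoxide closes ring B (five-membered); the bulky di-tert-butyl biaryl phosphine favours reductive elimination over β-hydride loss. No bond to either stereocentre is broken, so (1S,2S) in 5 becomes the trans (2S,3S) ring.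

Step 5
Reactants: 6 (2S,3S)-6-(benzyloxy)-3-methyl-2-(3,4,5-trimethoxyphenyl)-2,3-dihydrobenzofuran
Product: 7 (2S,3S)-3-methyl-2-(3,4,5-trimethoxyphenyl)-2,3-dihydrobenzofuran-6-ol
Conditions: H2 (1 atm), Pd/C, EtOAc, rt
Reagents that add atoms: none
Why: Hydrogenolysis of the aryl benzyl ether, which is cleaved faster than the cyclic benzylic C2–O1 bond at 1 atm if the reaction is stopped at full conversion.

Step 6
Reactants: 7 (2S,3S)-3-methyl-2-(3,4,5-trimethoxyphenyl)-2,3-dihydrobenzofuran-6-ol
Product: 9 (2S,3S,3aR)-3a-allyl-3-methyl-2-(3,4,5-trimethoxyphenyl)-3,3a-dihydrobenzofuran-6(2H)-one, via aryloxy-λ3-iodane 8 (not isolated)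
Conditions: PhI(OAc)2 (1.2 equiv), allylSiMe3 (5 equiv), (CF3)2CHOH/CH2Cl2, −20 to 0 °C
Reagents that add atoms: allyltrimethylsilane, C=CC[Si](C)(C)C
Why: Ligand exchange on trivalent iodine gives 8, which ionises in the fluorinated alcohol to a phenoxonium ion with loss of iodobenzene; the charge sits on C5, C7 and C3a, the allylsilane bonds to C3a, and the β-silyl cation gives up Me3Si to acetate (oxidative Hosomi–Sakurai reaction). The closest known reaction type is the para-allylation of 4-alkylphenols with PhI(OAc)2 and allyltrimethylsilane in hexafluoropropan-2-ol, which gives 4-allyl-4-alkylcyclohexa-2,5-dienones. No ring is closed; ring A is dearomatised and C3a becomes quaternary. C3a is controlled by C3: in the planar cation the C3 methyl group covers one face of C3a and the C3 hydrogen the other, while the C2 aryl group is one atom further away and pseudo-equatorial, so the silane should enter on the hydrogen face and place allyl trans to methyl and cis to aryl. The descriptor of 9 is 3aR only because C5 carries no oxygen yet; the geometry is that of 12. The step needs attack at C3a and not at C5 or C7: C3a is the only charged carbon bearing an alkyl group, attack there gives the neutral vinylogous ester dienone at once, and no donor sits on a charged carbon (O1 is on the uncharged C7a, and the C5 methoxy group is absent for this reason). The phenol is the only group that binds iodine, so the trimethoxyphenyl ring, the benzylic ether and the product alkene are left alone. At 0 °C or below the dienone cannot return to an arene by [3,3] shifts.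

Step 7
Reactants: 9 (2S,3S,3aR)-3a-allyl-3-methyl-2-(3,4,5-trimethoxyphenyl)-3,3a-dihydrobenzofuran-6(2H)-one
Product: 10 (2S,3S,3aS,4S,5S)-3a-allyl-4,5-epoxy-3-methyl-2-(3,4,5-trimethoxyphenyl)-3,3a,4,5-tetrahydrobenzofuran-6(2H)-one
Conditions: t-BuOOH, DBU, CH2Cl2, 0 °C to rt
Reagents that add atoms: tert-butyl hydroperoxide, CC(C)(C)OO
Why: Weitz–Scheffer nucleophilic epoxidation: the peroxide anion adds only to the C4=C5 enone, because C7a is deactivated by O1 and the allyl double bond is not electrophilic. The oxirane is drawn on the allyl face, anti to C3 and its methyl group; the other face would serve equally, since C4 and C5 become sp2 again in step 8.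

Step 8
Reactants: 10 (2S,3S,3aS,4S,5S)-3a-allyl-4,5-epoxy-3-methyl-2-(3,4,5-trimethoxyphenyl)-3,3a,4,5-tetrahydrobenzofuran-6(2H)-one
Product: 12 (2S,3S,3aS)-3a-allyl-5-methoxy-3-methyl-2-(3,4,5-trimethoxyphenyl)-3,3a-dihydrobenzofuran-6(2H)-one, via hydroxy methoxy ketone 11 (not isolated)
Conditions: NaOMe, MeOH, 50 °C
Reagents that add atoms: methanol (as sodium methoxide), CO
Why: Alkoxide opening of an α,β-epoxy ketone: methoxide attacks C5 (α to the carbonyl, not the neopentyl C4) with inversion to give 11, and E1cB loss of the C4 hydroxyl restores C4=C5, now bearing the methoxy group. C2, C3 and C3a are not touched, and the temperature stays below that of allyl [3,3] shifts.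

## Compound list

1 | 4-bromo-3-chlorophenol | Oc1ccc(Br)c(Cl)c1 | starting material
2 | 4-(benzyloxy)-1-bromo-2-chlorobenzene | Clc1cc(OCc2ccccc2)ccc1Br | intermediate
3 | 1-(3,4,5-trimethoxyphenyl)propan-1-one | CCC(=O)c1cc(OC)c(OC)c(OC)c1 | starting material
4 | (±)-2-[4-(benzyloxy)-2-chlorophenyl]-1-(3,4,5-trimethoxyphenyl)propan-1-one | CC(C(=O)c1cc(OC)c(OC)c(OC)c1)c1ccc(OCc2ccccc2)cc1Cl | intermediate
5 | (1S,2S)-2-[4-(benzyloxy)-2-chlorophenyl]-1-(3,4,5-trimethoxyphenyl)propan-1-ol | C[C@H]([C@H](O)c1cc(OC)c(OC)c(OC)c1)c1ccc(OCc2ccccc2)cc1Cl | intermediate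
6 | (2S,3S)-6-(benzyloxy)-3-methyl-2-(3,4,5-trimethoxyphenyl)-2,3-dihydrobenzofuran | C(c1ccccc1)Oc1ccc2c(c1)O[C@H](c1cc(OC)c(OC)c(OC)c1)[C@H]2C | intermediate
7 | (2S,3S)-3-methyl-2-(3,4,5-trimethoxyphenyl)-2,3-dihydrobenzofuran-6-ol | Oc1ccc2c(c1)O[C@H](c1cc(OC)c(OC)c(OC)c1)[C@H]2C | intermediate
8 | {[(2S,3S)-3-methyl-2-(3,4,5-trimethoxyphenyl)-2,3-dihydrobenzofuran-6-yl]oxy}(phenyl)-λ3-iodanyl acetate | CC(=O)OI(Oc1ccc2c(c1)O[C@H](c1cc(OC)c(OC)c(OC)c1)[C@H]2C)c1ccccc1 | intermediate (not isolated)
9 | (2S,3S,3aR)-3a-allyl-3-methyl-2-(3,4,5-trimethoxyphenyl)-3,3a-dihydrobenzofuran-6(2H)-one | C=CC[C@]12C=CC(=O)C=C1O[C@H](c1cc(OC)c(OC)c(OC)c1)[C@H]2C | intermediate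
10 | (2S,3S,3aS,4S,5S)-3a-allyl-4,5-epoxy-3-methyl-2-(3,4,5-trimethoxyphenyl)-3,3a,4,5-tetrahydrobenzofuran-6(2H)-one | C=CC[C@]12[C@@H]3O[C@@H]3C(=O)C=C1O[C@H](c1cc(OC)c(OC)c(OC)c1)[C@H]2C | intermediate
11 | (2S,3S,3aS,4S,5R)-3a-allyl-4-hydroxy-5-methoxy-3-methyl-2-(3,4,5-trimethoxyphenyl)-3,3a,4,5-tetrahydrobenzofuran-6(2H)-one | C=CC[C@]12[C@H](O)[C@@H](OC)C(=O)C=C1O[C@H](c1cc(OC)c(OC)c(OC)c1)[C@H]2C | intermediate (not isolated)
12 | (2S,3S,3aS)-3a-allyl-5-methoxy-3-methyl-2-(3,4,5-trimethoxyphenyl)-3,3a-dihydrobenzofuran-6(2H)-one | C=CC[C@]12C=C(OC)C(=O)C=C1O[C@H](c1cc(OC)c(OC)c(OC)c1)[C@H]2C | target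

## Step count and least certain steps

Total steps: 8. Longest linear sequence: 8 steps (1 to 12).

**Step 6 (key step).** Three things may go wrong:
- bonding of the allylsilane at the ortho carbons C5 or C7, followed by rearomatisation;
- loss of the C3 proton from the phenoxonium ion, followed by aromatisation of ring B;
- insufficient facial bias at C3a.

The fallback sets out from 5 and returns at 9; it makes C3a first as a non-stereogenic carbon and lets ring closure decide its configuration. Silylation (t-BuMe2SiOTf, 2,6-lutidine) gives the silyl ether F1. Hydrogenolysis over Pd/C with NaOAc removes both the benzyl group and the chlorine to give the para-substituted phenol F2. The same PhI(OAc)2/allylsilane reaction, now on a plain 4-alkylphenol that needs no facial selectivity, gives the dienone F3, whose two ring arms are alike. The silyl group is there to stop Grob-type cleavage of the C2–C3 bond in the cation. Bu4NF then frees the C2 alkoxide, which adds reversibly to one of the two diastereotopic enone arms (desymmetrising oxa-Michael addition) to give the cis-fused enone F4. Under equilibration the aryl group should take the convex face, which again puts allyl cis to aryl and trans to methyl. Dehydrogenation across C7–C7a with IBX in DMSO gives 9.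

**Step 4.** β-Hydride loss from the palladium alkoxide, or failure of oxidative addition into the electron-rich, ortho-branched aryl chloride, may stop the ring closure. The fallback sets out from 3 and returns at 7; it closes ring B at the benzylic carbon instead. α-Arylation of 3 with 2,4-bis(benzyloxy)-1-bromobenzene F5 (from 4-bromoresorcinol and benzyl bromide) gives the ketone F6. The transfer hydrogenation of step 3 gives the alcohol F7, and hydrogenolysis frees the triol F8. Catalytic TsOH in CH2Cl2 ionises the benzylic alcohol, and the ortho phenol captures the cation trans to the C3 methyl group, giving 7 directly. C2 is then set by C3, so only the C3 configuration from the reduction matters.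

**Step 8.** Retro-aldol cleavage of the C4 alkoxide of 11, opening of ring B by methoxide exchange at C7a, or incomplete dehydration may compete. The fallback sets out from 10 and returns at 12; it puts the oxygen in first and the methyl group second. LiOH in aqueous THF opens the epoxide and dehydrates to the diosphenol F9, driven by deprotonation of the acidic enol. Me2SO4/K2CO3 in acetone then methylates the enol oxygen.

**Step 7.** Conjugate addition of the peroxide at the neopentyl carbon C4, shielded by the allyl group on one face and the C3 methyl group on the other, may be slower than base-induced decay of the dienone. The fallback sets out from 9 and returns at 12; it uses a small hydride in place of the peroxide. LiBH(s-Bu)3 reduces the C4=C5 enone in the 1,4-sense (the vinylogous ester is inert), and the enolate is hydroxylated with 2-(phenylsulfonyl)-3-phenyloxaziridine to give the hydroxy ketone F10 (either C5 epimer serves). Dess–Martin periodinane gives the 1,2-dione, which enolises toward C4 to the diosphenol F9, methylated as above.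

## Further compounds

F1 | step 6 | tert-butyl{(1S,2S)-2-[4-(benzyloxy)-2-chlorophenyl]-1-(3,4,5-trimethoxyphenyl)propoxy}dimethylsilane | C[C@H]([C@H](O[Si](C)(C)C(C)(C)C)c1cc(OC)c(OC)c(OC)c1)c1ccc(OCc2ccccc2)cc1Cl
F2 | step 6 | 4-[(1S,2S)-1-[(tert-butyldimethylsilyl)oxy]-1-(3,4,5-trimethoxyphenyl)propan-2-yl]phenol | C[C@H]([C@H](O[Si](C)(C)C(C)(C)C)c1cc(OC)c(OC)c(OC)c1)c1ccc(O)cc1
F3 | step 6 | 4-allyl-4-[(1S,2S)-1-[(tert-butyldimethylsilyl)oxy]-1-(3,4,5-trimethoxyphenyl)propan-2-yl]cyclohexa-2,5-dien-1-one | C=CCC1(C=CC(=O)C=C1)[C@H](C)[C@H](O[Si](C)(C)C(C)(C)C)c1cc(OC)c(OC)c(OC)c1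
F4 | step 6 | (2S,3S,3aR,7aR)-3a-allyl-3-methyl-2-(3,4,5-trimethoxyphenyl)-3,3a,7,7a-tetrahydrobenzofuran-6(2H)-one | C=CC[C@]12C=CC(=O)C[C@H]1O[C@H](c1cc(OC)c(OC)c(OC)c1)[C@H]2C
F5 | step 4 | 2,4-bis(benzyloxy)-1-bromobenzene | Brc1ccc(OCc2ccccc2)cc1OCc1ccccc1
F6 | step 4 | (±)-2-[2,4-bis(benzyloxy)phenyl]-1-(3,4,5-trimethoxyphenyl)propan-1-one | CC(C(=O)c1cc(OC)c(OC)c(OC)c1)c1ccc(OCc2ccccc2)cc1OCc1ccccc1
F7 | step 4 | (1S,2S)-2-[2,4-bis(benzyloxy)phenyl]-1-(3,4,5-trimethoxyphenyl)propan-1-ol | C[C@H]([C@H](O)c1cc(OC)c(OC)c(OC)c1)c1ccc(OCc2ccccc2)cc1OCc1ccccc1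
F8 | step 4 | 4-[(1S,2S)-1-hydroxy-1-(3,4,5-trimethoxyphenyl)propan-2-yl]benzene-1,3-diol | C[C@H]([C@H](O)c1cc(OC)c(OC)c(OC)c1)c1ccc(O)cc1O
F9 | step 8 | (2S,3S,3aS)-3a-allyl-5-hydroxy-3-methyl-2-(3,4,5-trimethoxyphenyl)-3,3a-dihydrobenzofuran-6(2H)-one | C=CC[C@]12C=C(O)C(=O)C=C1O[C@H](c1cc(OC)c(OC)c(OC)c1)[C@H]2C
F10 | step 7 | (2S,3S,3aR,5S)-3a-allyl-5-hydroxy-3-methyl-2-(3,4,5-trimethoxyphenyl)-3,3a,4,5-tetrahydrobenzofuran-6(2H)-one | C=CC[C@]12C[C@H](O)C(=O)C=C1O[C@H](c1cc(OC)c(OC)c(OC)c1)[C@H]2C
A1 | alternative 1 | 2-allyl-4,4,5-trimethoxycyclohexa-2,5-dien-1-one | C=CCC1=CC(OC)(OC)C(OC)=CC1=O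
A2 | alternative 1 | (E)-1,2,3-trimethoxy-5-(prop-1-en-1-yl)benzene | C/C=C/c1cc(OC)c(OC)c(OC)c1
A3 | alternative 2 | (2S,3S)-5-methoxy-3-methyl-2-(3,4,5-trimethoxyphenyl)-2,3-dihydrobenzofuran-6-ol | COc1cc2c(cc1O)O[C@H](c1cc(OC)c(OC)c(OC)c1)[C@H]2C
A4 | alternative 2 | (2S,3S)-6-(allyloxy)-5-methoxy-3-methyl-2-(3,4,5-trimethoxyphenyl)-2,3-dihydrobenzofuran | COc1cc2c(cc1OCC=C)O[C@H](c1cc(OC)c(OC)c(OC)c1)[C@H]2C
A5 | alternative 3 | 2,5-dimethoxybenzoic acid | COc1ccc(OC)c(C(=O)O)c1
A6 | alternative 3 | (±)-1-allyl-2,5-dimethoxycyclohexa-2,5-diene-1-carboxylic acid | C=CCC1(C(=O)O)C=C(OC)CC=C1OC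
A7 | alternative 3 | (±)-1-allyl-2,5-dimethoxy-4-oxocyclohexa-2,5-diene-1-carboxylic acid | C=CCC1(C(=O)O)C=C(OC)C(=O)C=C1OC
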